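**Retrosynthetic overview**

- Feature: in pyran ring C (chroman numbering O1, C2, C3, C4, C4a, C8a; ring A is the fused benzo ring, ring B the aryl group on C2) the chain C2–C3(isopropyl)–C4(isobutyl) has the carbon skeleton of the self-aldol dimer of isovaleraldehyde 1 (aldol 2, dehydrated to enal 3), and it lies between two phloroglucinol (4) nuclei.
- Disconnections: the four formyl C–C bonds at C6, C8, C3′ and C5′ come off first; then C2–C1′, O1–C2 and C4–C4a are cut in one operation, which leaves 3 and two molecules of 4.
- Forward: 3 and 4 give lactol 5 (ring C closed), which through 4H-chromene 6 takes up a second 4 to give pentaphenol 7; N,N-dimethylformamide 8 then delivers four formyl groups via iminium salt 9 to sideroxylonal A 10.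
- Ring order: rings A and B are bought as 4, and ring C is the only ring made; C4 is set by a chiral amine, and C3 and C2 are relayed from C4.

Key step: step 2

Remark: the sense of induction of the cinchona-derived primary amine with this acyclic α-branched enal cannot be fixed on paper; the quinine-derived amine is written, and its quinidine-derived pseudoenantiomer takes its place should a pilot run deliver the (4R) series.

**Route**

Step 1
Reactants: 1 isovaleraldehyde (3-methylbutanal), two molecules
Product: 3 (E)-2-isopropyl-5-methylhex-2-enal, via aldol 2 (not isolated)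
Conditions: NaOH (aq. 2 M, 0.2 equiv), MeOH, 65 °C; distillation
Reagents that add atoms: none
Why: Hydroxide-mediated self-aldol addition of 1 gives aldol 2, whose E1cB dehydration (aldol condensation) should yield the conjugated enal as the thermodynamically preferred (E)-isomer with isobutyl trans to the formyl group; no stereocentre is formed.

Step 2
Reactants: 3 (E)-2-isopropyl-5-methylhex-2-enal; 4 phloroglucinol (two molecules incorporated, used in excess)
Product: 7 (2R,3R,4S)-4-isobutyl-3-isopropyl-2-(2,4,6-trihydroxyphenyl)chroman-5,7-diol, via lactol 5 (not isolated), via 4H-chromene 6 (not isolated)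
Conditions: 4 (3 equiv), 9-amino-9-deoxy-epi-quinine (20 mol%), CF3CO2H (40 mol%), THF, rt; then CF3CO2H (10 equiv), 0 °C → rt
Reagents that add atoms: none
Why: Proposed new method: the primary ammonium salt condenses with the α-branched enal 3 to an iminium ion, 4 adds through carbon to the Si face of the β-carbon (C4–C4a), and after C-protonation of the enamine and hydrolysis the ortho hydroxyl closes ring C on the aldehyde by 6-exo-trig hemiacetalisation (O1–C2) to lactol 5; added CF3CO2H then ionises 5 to the benzopyranyl oxocarbenium ion, which exchanges H3 through 4H-chromene 6 and is captured at C2 by a second molecule of 4 (C2–C1′). The closest known reactions are the amine-catalysed Friedel–Crafts alkylation/hemiacetalisation of electron-rich phenols with β-substituted enals to chroman-2-ols, the primary-amine iminium activation of α-branched enals towards indoles, and the acid-mediated C-arylation of lactols by phloroglucinols; the pairing of an α-branched enal with a phenol and the merger in one flask are the untested parts. C4 (S) is set by the chiral amine alone, which must shield the Re face of the β-carbon. C3 is not trusted from the amine stage but re-set in acid: the C4 isobutyl group is held pseudoaxial by peri strain with the C5 hydroxyl, 6 is therefore protonated at C3 on the opposite face, and the resulting 3,4-cis cation is the one with an unhindered face, so it is the one that is arylated (Curtin–Hammett). C2 follows because 4 enters anti to both alkyl groups and reversible O1–C2 ionisation of the electron-rich benzylic ether leaves the aryl group equatorial, which gives (2R,3R,4S). The step needs 1,4- over 1,2-addition, single alkylation of each molecule of 4 and C- over O-arylation; the α-isopropyl group that screens the iminium carbon, the threefold symmetry and the excess of 4, and the reversibility of O-arylation under acid should secure these.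

Step 3
Reactants: 7 (2R,3R,4S)-4-isobutyl-3-isopropyl-2-(2,4,6-trihydroxyphenyl)chroman-5,7-diol; 8 N,N-dimethylformamide
Product: 10 sideroxylonal A, via tetrakis(iminium) chloride 9 (not isolated)
Conditions: POCl3 (6 equiv), DMF 8 (excess), EtOAc, 0 °C → rt; then H2O, 50 °C
Reagents that add atoms: N,N-dimethylformamide 8, CN(C)C=O (the four formyl CH units); water, O (the four formyl oxygens)
Why: Vilsmeier–Haack formylation: the chloroiminium ion from POCl3 and 8 should attack the four unsubstituted ring carbons (C6, C8, C3′, C5′), each flanked by two oxygen-bearing carbons, the free hydroxyls keep each ring nucleophilic enough for a second substitution, and water hydrolyses iminium salt 9 to the aldehydes; no stereocentre is formed or broken, and C2, the only one that acid could touch, already carries its favoured equatorial aryl group.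

**Compound list**

1 | isovaleraldehyde (3-methylbutanal) | CC(C)CC=O | starting material
2 | 3-hydroxy-2-isopropyl-5-methylhexanal (aldol, diastereomer mixture, formed in the flask) | CC(C)CC(O)C(C(C)C)C=O | intermediate
3 | (E)-2-isopropyl-5-methylhex-2-enal | CC(C)C/C=C(\C(C)C)C=O | intermediate
4 | phloroglucinol (benzene-1,3,5-triol) | Oc1cc(O)cc(O)c1 | starting material
5 | (4S)-4-isobutyl-3-isopropylchroman-2,5,7-triol (lactol, C2 anomers and C3 epimers, formed in the flask) | CC(C)C[C@@H]1c2c(O)cc(O)cc2OC(O)C1C(C)C | intermediate
6 | (4S)-4-isobutyl-3-isopropyl-4H-chromene-5,7-diol (formed in the flask) | CC(C)C[C@@H]1c2c(O)cc(O)cc2OC=C1C(C)C | intermediate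
7 | (2R,3R,4S)-4-isobutyl-3-isopropyl-2-(2,4,6-trihydroxyphenyl)chroman-5,7-diol (pentaphenol, tetra-desformyl sideroxylonal A; 2,3-trans, 3,4-cis) | CC(C)C[C@@H]1c2c(O)cc(O)cc2O[C@@H](c2c(O)cc(O)cc2O)[C@@H]1C(C)C | intermediate
8 | N,N-dimethylformamide | CN(C)C=O | starting material
9 | tetrakis(N,N-dimethyliminium) tetrachloride corresponding to 10 (formed in the flask) | CC(C)C[C@@H]1c2c(O)c(C=[N+](C)C)c(O)c(C=[N+](C)C)c2O[C@@H](c2c(O)c(C=[N+](C)C)c(O)c(C=[N+](C)C)c2O)[C@@H]1C(C)C.[Cl-].[Cl-].[Cl-].[Cl-] | intermediate
10 | sideroxylonal A, (2R,3R,4S)-2-(3,5-diformyl-2,4,6-trihydroxyphenyl)-5,7-dihydroxy-4-isobutyl-3-isopropylchroman-6,8-dicarbaldehyde | CC(C)C[C@@H]1c2c(O)c(C=O)c(O)c(C=O)c2O[C@@H](c2c(O)c(C=O)c(O)c(C=O)c2O)[C@@H]1C(C)C | target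

**Step count**

Total steps: 3. Longest linear sequence: 3 steps (1 → 3 → 7 → 10).

**Steps most likely to fail**

1. Step 2 (Proposed new method). What may go wrong:
- slow iminium formation from the α-branched enal;
- competing 1,2-addition with ring closure to a 2H-chromene;
- weak facial discrimination at C4;
- incomplete re-setting of C3, or its erosion if the C2–C1′ bond begins to cleave reversibly on long acid exposure;
- further arylation of the product to oligomers or to a ring-opened bis(aryl)methane.

Fallback with known chemistry, setting out from 1 and 4 and coming back at lactol 5. Phloroglucinol 4 (in excess), 1 and sodium p-toluenesulfinate in aqueous HCO2H should give racemic 2-(3-methyl-1-tosylbutyl)benzene-1,3,5-triol F1 (three-component sulfone formation of an electron-rich phenol). NaHCO3 eliminates sulfinate to the ortho-quinone methide 3,5-dihydroxy-6-(3-methylbutylidene)cyclohexa-2,4-dien-1-one F2. This is trapped in the same flask by the enamine of a further molecule of 1 with α,α-diphenylprolinol trimethylsilyl ether (enantiomer chosen for the (4S) series), and hemiacetalisation gives 5. Enamine Michael addition to ortho-quinone methides made in situ from 2-(1-tosylalkyl)phenols is a known entry to 3,4-disubstituted chroman-2-ols. Here C3–C4 is the bond made. The major diastereomer of 5 is purified, so that the later re-setting of C3 cannot erode the purity at C4, and is then treated with 4 and CF3CO2H as in the second stage of step 2 to reach 7.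

2. Step 3. What may go wrong:
- stalling before the fourth substitution as each formyl group deactivates its ring;
- acid-induced ipso attack at C1′ with loss of ring B;
- opening of ring C by O1–C2 ionisation.

Fallback, setting out from 7 and coming back at 10. Exhaustive O-methylation (Me2SO4, K2CO3, acetone) should give (2R,3R,4S)-4-isobutyl-3-isopropyl-5,7-dimethoxy-2-(2,4,6-trimethoxyphenyl)chroman F3. Fourfold Rieche formylation (Cl2CHOMe, TiCl4, CH2Cl2, −78 → 0 °C) should give (2R,3R,4S)-2-(3,5-diformyl-2,4,6-trimethoxyphenyl)-4-isobutyl-3-isopropyl-5,7-dimethoxychroman-6,8-dicarbaldehyde F4. Every methoxy group of F4 is ortho to a formyl group, so chelation-assisted ether cleavage with BCl3 (CH2Cl2, −78 °C → rt) should release 10.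

3. Step 1. What may go wrong:
- over-condensation to trimers;
- loss of aldehyde by Cannizzaro or Tishchenko reactions;
- formation of an E/Z mixture.

Fallback, setting out from 1 and coming back at 3: a directed aldol condensation through a metalated imine. Aldehyde 1 and cyclohexylamine give N-cyclohexyl-3-methylbutan-1-imine F5. Deprotonation with lithium diisopropylamide, LiN(i-Pr)2 (THF, −78 °C), and addition of one equivalent of 1 give the β-hydroxy imine 3-[(cyclohexylimino)methyl]-2,6-dimethylheptan-4-ol F6. Warm aqueous oxalic acid then hydrolyses the imine and dehydrates the aldol to 3.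

**Further compounds**

F1 | step 2 | 2-(3-methyl-1-tosylbutyl)benzene-1,3,5-triol (racemic) | CC(C)CC(c1c(O)cc(O)cc1O)S(=O)(=O)c1ccc(C)cc1
F2 | step 2 | 3,5-dihydroxy-6-(3-methylbutylidene)cyclohexa-2,4-dien-1-one (ortho-quinone methide, not isolated) | CC(C)CC=C1C(=O)C=C(O)C=C1O
F3 | step 3 | (2R,3R,4S)-4-isobutyl-3-isopropyl-5,7-dimethoxy-2-(2,4,6-trimethoxyphenyl)chroman | CC(C)C[C@@H]1c2c(OC)cc(OC)cc2O[C@@H](c2c(OC)cc(OC)cc2OC)[C@@H]1C(C)C
F4 | step 3 | (2R,3R,4S)-2-(3,5-diformyl-2,4,6-trimethoxyphenyl)-4-isobutyl-3-isopropyl-5,7-dimethoxychroman-6,8-dicarbaldehyde | CC(C)C[C@@H]1c2c(OC)c(C=O)c(OC)c(C=O)c2O[C@@H](c2c(OC)c(C=O)c(OC)c(C=O)c2OC)[C@@H]1C(C)C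
F5 | step 1 | N-cyclohexyl-3-methylbutan-1-imine | CC(C)CC=NC1CCCCC1
F6 | step 1 | 3-[(cyclohexylimino)methyl]-2,6-dimethylheptan-4-ol (β-hydroxy imine, not isolated) | CC(C)CC(O)C(C(C)C)C=NC1CCCCC1
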